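- Per hour is the unit of every constant here, so a constant times hours is a plain number, and for consecutive first-order steps that number tells us what survives.

    J → Z (k1 = 0.022 h⁻¹, Ea1 = 106 kJ mol⁻¹)
    Z → X (k2 = 0.10 h⁻¹, Ea2 = 95.0 kJ mol⁻¹)
    X → E (k3 = 0.041 h⁻¹, Ea3 = 95.0 kJ mol⁻¹)
    X → L (k4 = 0.0030 h⁻¹, Ea4 = 98.0 kJ mol⁻¹)
    D → J (k5 = 0.43 h⁻¹, Ea5 = 92.0 kJ mol⁻¹)
    (constants at 20 °C)

| setting | alpha | delta | theta |
|---|---|---|---|
| D | 0.050 M | 0.050 M | 0.050 M |
| time | 40 h | 40 h | 40 h |
| remark | at 20 °C until 20 h, from then on at 35 °C |  |  |
| temperature |  | 20 °C | 35 °C |

- the list of constants is for 20 °C, to be carried to other temperatures by the activation energies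

1. which flask leads in amount of J, in percent of the D charged ("all alike" within 1.5 percentage points) (alpha / delta / theta / all alike)
2. how much J is there at the end, in percent of the D charged: alpha
3. how much J is there at the end, in percent of the D charged: delta
4. how much J is there at the end, in percent of the D charged: theta

- J is fed by D and drained by J → Z, and the later steps give nothing back to it. So we carry one number, the dose of J: the J → Z constant times the hours spent at each temperature, summed.
- Carried to the warm temperature by the activation energies, J → Z becomes 0.183 h⁻¹ and D → J becomes 2.70 h⁻¹.
- Flask theta takes a dose of 7.31, flask delta 0.880, and flask alpha 4.09.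
- For a bound from below, suppose D became J at once. Every J then suffers the whole dose, and J born later suffers less, so [J] stands above e to the minus dose: 41.5 % in delta, 1.67 % in alpha, 0.0669 % in theta.
- For a bound from above, we count the late birth. D → J is much faster than J → Z, and the two-step solution multiplies the lower bound by k5/(k5 − k1), less a term that dies with D. That factor is 1.05 cold and 1.07 warm.
- So we commit to 43.7 % in delta, 0.0718 % in theta, and 1.76 % in alpha, whose J is born cold. The leader is delta.
- The forecast says “D turns into J quickly in every flask”, names delta, and gives 1.76 % for alpha, 43.7 % for delta and 0.072 % for theta. These values stand at the top of our brackets.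
- The simulation names delta and gives 1.76 % for alpha, 43.7 % for delta and 0.0718 % for theta. In theta at 0.257 h, J was being made 15.2 times faster than it was used up, each step taken net. Now take a neighbour, theta read at 10 h: the dose is 1.83, so the bracket runs from 16.1 % to 17.3 %, and that flask holds J at 17.3 %.

All constants were chosen freely; what happens was integrated by code.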